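## The problem

1-O-Caffeoylquinic acid (21) is a single cyclohexane ring with four stereocentres. C1 is quaternary and carries the acylated oxygen O1 and the carboxyl carbon C7; C3, C4 and C5 are contiguous secondary carbinols. O1, O3 and O4 lie on one face of the ring, O5 and C7 on the other.

C1 is insulated from the carbinol centres by the methylenes C2 and C6, and its two ring branches differ only through the configurations at C3 and C5. Its configuration therefore cannot be relayed from the ring and is best fixed on its own, as is C5. C4 and C3 can then be derived from C5 by 1,2-induction.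

The caffeoyl group sits on the most hindered, tertiary oxygen while three secondary hydroxyls and the acid end free, so the regiochemistry of acylation has to be enforced by the topology of a late intermediate. The catechol is oxidation-sensitive, the cinnamate double bond would not survive ozonolysis, osmylation or dissolving-metal conditions, and the ester is base-labile. The acyl group must therefore arrive after all redox chemistry and be unmasked by acid alone.

The feature that invites the key step is the C3–C4 bond. It joins two carbinol carbons whose hydroxyls are cis, with O5 trans next to O4. Cutting it leaves two aldehydes of like polarity linked through C2–C1–C6–C5, a 1,6-dialdehyde in which a C5 silyloxy group sits alpha to the C4 aldehyde. A second useful feature is that O5 and C7 are cis, so a 1,5-lactone can mask both and leave O1 as the only free hydroxyl.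

## Retrosynthesis

**Ester and protecting groups (21 ⇒ 20 ⇒ 16 + 19).** The caffeoyl C(=O)–O1 bond is cut last. In the forward sense the acid chloride 19, made from caffeic acid 17 through its diacetate 18, acylates the bicyclic lactone acetonide 16. In 16, O3 and O4 are tied in an isopropylidene acetal and O5 and C7 in the 1,5-lactone, so O1 is the only nucleophile. Acetates, acetonide and lactone are all acid-labile, so one aqueous acid treatment of 20 should give 21 without base. Acylating earlier is excluded because the cinnamate alkene and catechol esters would meet ozone and divalent samarium.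

**Lactone O5–C7 (16 ⇒ 14 ⇒ 13).** The lactone bond is traced to an acyl transfer within 14. There O1 and C7 are held in a pivalaldehyde-derived dioxolanone and O5 is a silyl ether. Desilylation gives the C5 alcohol 15, whose oxygen is cis to C7 and should attack the activated acylal carbonyl. The auxiliary is expelled as pivalaldehyde, which frees O1 and closes the lactone in the same operation. Diol 13 needs only acetonide formation to become 14. The alternative of full hydrolysis to the free tetrol acid and re-protection is longer and is kept as a fallback.

**Ring bond C3–C4 (13 ⇒ 12).** This is the strategic cut. Reductive union of the C3 and C4 aldehyde carbons of dialdehyde 12 closes the ring and creates both remaining stereocentres. It removes the carbocycle and two of four stereocentres in one step. It is preferred over cuts at C1–C2 or C1–C6 because those would make the quaternary centre during ring closure, whereas here C1 and C5 are in place beforehand. The forward reaction must give the cis-diol and place it trans to O5.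

**Aldehydes and the C5 carbinol (12 ⇒ 11 ⇒ 10 ⇒ 9).** Both aldehydes are unveiled together by cleaving two alkenes of 11, an allyl group (C2–C3) and a styryl group at C4. The silyl ether 11 comes from allylic alcohol 10, and 10 from enone 9 by reagent-controlled 1,2-reduction, which sets C5. A β-phenyl enone is chosen over a plain vinyl ketone deliberately. A terminal vinyl group is hardly larger than the CH2 on the other side of the carbonyl, and such a ketone is a polymerisable Michael acceptor. The styryl ketone belongs to the enone class on which oxazaborolidine reductions are most dependable. The phenyl carbon is lost on ozonolysis, so the change costs no step.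

**Bond C4–C5 (9 ⇒ 8 + 7).** The enone is cut at the acyl–alkenyl bond. Acid chloride 8, made from acid 6, is coupled with styrylstannane 7 under neutral palladium catalysis. Neutral conditions matter because the ketone of 9 has the acetal oxygen O1 in the β-position. Basic organometallic additions would also attack the dioxolanone carbonyl.

**Quaternary centre C1 (6 ⇒ 3 + 4; 3 ⇒ 1 + 2).** The C1–C2 bond is cut to the dilithium enolate 5 of dioxolanone acid 3 and allyl bromide 4. Acid 3 is the cis acetal of (S)-malic acid 1 with pivalaldehyde 2. The acetal carbon stores the chirality of 1 while C1 is trigonal, and the tert-butyl group sends the allyl group to the face formerly occupied by hydrogen. This gives net retention. Malate C2 becomes C1, its C1 carboxyl becomes C7, its CH2CO2H arm becomes C6–C5, and the allyl group supplies C2–C3.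

## Roads not taken

**Alternative 1:** Passerini assembly of the tertiary acyloxy acid.
- **Cut and key step.** The C1–C7 bond and the caffeoyl C(=O)–O1 bond are cut together. Ketone A1, acid 18 and the convertible isocyanide A2 would combine to the acyloxy anilide A3.
- **Merits.** This is the most convergent way to the hindered ester. It avoids acylating a tertiary alcohol, which is a weak step of the chosen plan, and all three ring carbinols are present before the key step.
- **Weak points.**
  - The realistic source of A1 is oxidative removal of C7 from a natural cyclitol acid, so the route largely dismantles what it then rebuilds.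
  - The C1 configuration depends on the facial preference of a small, rod-like isocyanide on a cyclohexanone. The required product has the new C–C bond equatorial, whereas such nucleophiles tend to enter axially.
  - Passerini reactions of ketones are slow, and A1 is a β-silyloxy ketone that can eliminate.
  - Converting the anilide of A3 into the free acid requires activation and nucleophilic cleavage next to a cinnamate and two aryl acetates.
- **Comparison.** On step count from A1 this road is shorter. The chosen plan offers in return an unambiguous C1 configuration from malic acid and an endgame that uses acid only.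

**Alternative 2:** Enantioselective Diels–Alder reaction.
- **Cut and key step.** C1–C6 and C2–C3 are cut. Diene A4 would add to the 2-acyloxyacrolein A5 under chiral amine-salt catalysis to give cyclohexene A6.
- **Merits.** The ring, the quaternary centre and the ester are formed in one catalytic asymmetric step from achiral materials. No chiral pool and no stoichiometric metal are needed. In these respects it is better than the chosen plan.
- **Weak points.**
  - A6 contains one stereocentre and none of the three ring oxygens. Its double bond spans C4–C5, so a 4,5-trans-diol and a C3 hydroxyl cis to O4 remain to be installed.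
  - The two allylic methylenes C3 and C6 differ only in their distance from C1, and the only directing element for facial control is the remote quaternary centre.
  - Every oxidant used must spare the cinnamate alkene.
  - A4 is an unactivated diene and A5 carries a second acrylate-type double bond.
- **Comparison.** The ring is reached faster, but the main difficulty of the target is postponed. The chosen plan places all oxygens before or during ring closure and keeps the caffeoyl unit away from oxidants.

**Alternative 3:** Reformatsky ring closure.
- **Cut and key step.** The C1–C6 bond is cut. Metal insertion into the C–Br bond of bromomethyl ketone A7 and addition of the enolate to the C1 keto ester carbonyl would give A8.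
- **Merits.** The ring and the quaternary carbinol form together, C3 and C4 come from a cheap cis-diol acetonide, and no ozonolysis or samarium is needed. On reagent cost it is better.
- **Weak points.**
  - C1 is created in the closure and must be controlled across the forming ring by the acetonide alone.
  - A7 has three electrophilic carbonyls and an enolisable keto ester with the C3 oxygen in the β-position, so elimination threatens before cyclisation.
  - A8 is a β-hydroxy ketone prone to retro-aldol cleavage and to loss of the C1 oxygen.
  - The C5 ketone still needs a stereoselective reduction to the alcohol trans to O4.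
- **Comparison.** Step counts are similar. This road has two uncertain stereochemical events, at C1 and C5. The chosen plan has one, at C3/C4, which follows a known trend, with C1 and C5 fixed beforehand by independent controls.

Key step: step 7

## Route

Remarks on the chemistry: ring carbons are numbered as in quinic acid throughout. Metal alkoxides that only await protonation and the peroxidic ozonolysis intermediates are transient mixtures and are not numbered.

Step 1
Reactants: 1 (S)-malic acid; 2 pivalaldehyde
Product: 3 2-[(2S,4S)-2-tert-butyl-5-oxo-1,3-dioxolan-4-yl]acetic acid (tert-butyl and CH2CO2H cis)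
Conditions: 2 (1.5 equiv), TsOH·H2O (cat.), H2SO4 (cat.), pentane, reflux, Dean–Stark; recrystallisation
Reagents that add atoms: pivalaldehyde (2), CC(C)(C)C=O
Why: Acid-catalysed acetalisation of the α-hydroxy acid unit favours the five-membered dioxolanone over the six-membered alternative; under equilibrating conditions the cis acetal (new acetal carbon S) should predominate and is purified by crystallisation.

Step 2
Reactants: 3 2-[(2S,4S)-2-tert-butyl-5-oxo-1,3-dioxolan-4-yl]acetic acid; 4 allyl bromide
Product: 6 2-[(2S,4S)-2-tert-butyl-5-oxo-4-(prop-2-en-1-yl)-1,3-dioxolan-4-yl]acetic acid (allyl trans to tert-butyl), via dilithium enolate carboxylate 5 (not isolated)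
Conditions: LiN(SiMe3)2 (2.2 equiv), THF, −78 °C; 4 (2 equiv), −78 → −30 °C; aq. HCl work-up
Reagents that add atoms: allyl bromide (4), C=CCBr
Why: Enolate alkylation under self-regeneration of the stereocentre: C1 becomes trigonal in 5, the acetal tert-butyl group shields one face, and allyl bromide should enter trans to it, at the position the hydrogen occupied. This sets C1 with net retention; the carboxylate is inert at this temperature.

Step 3
Reactants: 6 2-[(2S,4S)-2-tert-butyl-5-oxo-4-(prop-2-en-1-yl)-1,3-dioxolan-4-yl]acetic acid; 7 tributyl[(E)-2-phenylethenyl]stannane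
Product: 9 (2S,5S)-2-tert-butyl-5-[(3E)-2-oxo-4-phenylbut-3-en-1-yl]-5-(prop-2-en-1-yl)-1,3-dioxolan-4-one, via acid chloride 8 (not isolated)
Conditions: (COCl)2 (1.5 equiv), Me2NCHO (cat.), CH2Cl2, 0 °C → rt, evaporate; then 7 (1.1 equiv), Pd(PPh3)4 (5 mol %), THF, 50 °C
Reagents that add atoms: tributyl[(E)-2-phenylethenyl]stannane (7), CCCC[Sn](CCCC)(CCCC)/C=C/c1ccccc1
Why: Stille acylation (acid chloride with alkenylstannane under zerovalent palladium) transfers the alkenyl group with retention of the E geometry. The neutral conditions spare the dioxolanone and avoid base-induced loss of the β-acetal oxygen from the new ketone.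

Step 4
Reactants: 9 (2S,5S)-2-tert-butyl-5-[(3E)-2-oxo-4-phenylbut-3-en-1-yl]-5-(prop-2-en-1-yl)-1,3-dioxolan-4-one
Product: 10 (2S,5S)-2-tert-butyl-5-[(2R,3E)-2-hydroxy-4-phenylbut-3-en-1-yl]-5-(prop-2-en-1-yl)-1,3-dioxolan-4-one
Conditions: (S)-Me-CBS oxazaborolidine [(3aS)-1-methyl-3,3-diphenyltetrahydro-1H,3H-pyrrolo[1,2-c][1,3,2]oxazaborole, C18H20BNO] (0.2 equiv), catecholborane (1.8 equiv), toluene, −78 °C; MeOH, then pH 7 buffer
Reagents that add atoms: none
Why: Corey–Bakshi–Shibata reduction: the catalyst binds the carbonyl anti to the larger conjugated styryl group and delivers hydride to the face that should give the R carbinol (C5 of quinic acid) under reagent control. Catecholborane at −78 °C should leave the allyl group and the lactone untouched and give only 1,2-reduction.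

Step 5
Reactants: 10 (2S,5S)-2-tert-butyl-5-[(2R,3E)-2-hydroxy-4-phenylbut-3-en-1-yl]-5-(prop-2-en-1-yl)-1,3-dioxolan-4-one
Product: 11 (2S,5S)-2-tert-butyl-5-[(2R,3E)-2-(tert-butyldimethylsilyloxy)-4-phenylbut-3-en-1-yl]-5-(prop-2-en-1-yl)-1,3-dioxolan-4-one
Conditions: TBSOTf (1.3 equiv), 2,6-lutidine (2 equiv), CH2Cl2, −78 °C
Reagents that add atoms: tert-butyldimethylsilyl triflate, CC(C)(C)[Si](C)(C)OS(=O)(=O)C(F)(F)F
Why: Silylation with a silyl triflate and a hindered base is fast at low temperature, so the γ-hydroxyl is capped before it can attack the dioxolanone carbonyl. The bulky silyloxy group is the control element of the key step.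

Step 6
Reactants: 11 (2S,5S)-2-tert-butyl-5-[(2R,3E)-2-(tert-butyldimethylsilyloxy)-4-phenylbut-3-en-1-yl]-5-(prop-2-en-1-yl)-1,3-dioxolan-4-one
Product: 12 (2R)-2-(tert-butyldimethylsilyloxy)-3-[(2S,4R)-2-tert-butyl-5-oxo-4-(2-oxoethyl)-1,3-dioxolan-4-yl]propanal
Conditions: O3, CH2Cl2, −78 °C; PPh3 (2.5 equiv), −78 °C → rt; rapid filtration through silica, used at once
Reagents that add atoms: ozone, [O-][O+]=O
Why: Double ozonolysis with reductive work-up cleaves the terminal and the styryl alkene to the C3 and C4 aldehydes under neutral conditions, which should preserve the α-silyloxy stereocentre. Benzaldehyde must be removed because it would consume the reductant of the next step.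

Step 7
Reactants: 12 (2R)-2-(tert-butyldimethylsilyloxy)-3-[(2S,4R)-2-tert-butyl-5-oxo-4-(2-oxoethyl)-1,3-dioxolan-4-yl]propanal
Product: 13 5-O-TBS-quinic acid O1,C7-pivalaldehyde dioxolanone (spiro 1,3-dioxolan-4-one at C1; O3-H and O4-H cis to each other and to O1; O5-TBS trans to them and cis to C7; acetal carbon S)
Conditions: SmI2 (0.1 M in THF, 3 equiv), t-BuOH (3 equiv), THF, −78 → −20 °C, slow addition of 12; pH 7 buffer
Reagents that add atoms: none
Why: Divalent samarium transfers one electron to one aldehyde to give a samarium-bound ketyl, which adds to the carbon of the second aldehyde held on the same trivalent samarium centre; a second electron transfer gives the diolate (coupling of two ketyls on one metal is the kinetically equivalent alternative), and tert-butanol and the work-up protonate it. The closest known reaction type is the SmI2 pinacol cyclisation of 1,6-dialdehydes, including α-alkoxy dialdehydes, to cis-cyclohexane-1,2-diols as used for cyclitols. The cyclohexane ring closes by 6-exo-trig attack of the ketyl carbon on the C=O carbon, forming the C3–C4 bond. C4 is controlled by C5: in the chair-like transition state the C5 silyloxy group is equatorial and the developing C4–O bond lies anti to it to minimise dipole and steric repulsion, so O4 should end trans to O5. C3 is controlled by C4 through the metal: both oxygens stay bound to samarium while the bond forms, which enforces the cis-diol and places O3 axial, cis to O1. This chair (O5 and O4 equatorial, O3 and O1 axial, C7 equatorial) is the one quinic acid itself prefers, so the fixed C1 centre is matched with the closure. The step needs diastereoselectivity at C3/C4, secured by the α-silyloxy group and samarium bridging, and chemoselectivity for the aldehydes over the dioxolanone, secured by the much faster reduction of aldehydes at low temperature without HMPA.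

Step 8
Reactants: 13 5-O-TBS-quinic acid O1,C7-pivalaldehyde dioxolanone
Product: 14 3,4-O-isopropylidene-5-O-TBS-quinic acid O1,C7-pivalaldehyde dioxolanone
Conditions: 2,2-dimethoxypropane (5 equiv), pyridinium p-toluenesulfonate (0.1 equiv), CH2Cl2, rt
Reagents that add atoms: 2,2-dimethoxypropane, COC(C)(C)OC
Why: Acid-catalysed transacetalisation closes a cis-fused dioxolane on the axial/equatorial cis-3,4-diol; the silyl ether and the acylal tolerate the mild acid.

Step 9
Reactants: 14 3,4-O-isopropylidene-5-O-TBS-quinic acid O1,C7-pivalaldehyde dioxolanone
Product: 16 3,4-O-isopropylidene-1,5-quinide (C7–O5 γ-lactone, cis-3,4-acetonide, free tertiary O1-H), via 5-hydroxy dioxolanone 15 (not isolated)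
Conditions: Bu4NF (1.2 equiv), THF, 0 °C → rt; AcOH quench
Reagents that add atoms: none
Why: Fluoride desilylation frees O5, which is cis to C7; after ring flip to the chair with O5 and C7 axial it should attack the activated acylal carbonyl (lactonisation by intramolecular acyl transfer). The hemiacetal leaving group collapses to pivalaldehyde and the C1 alkoxide, leaving O1 as the only free hydroxyl.

Step 10
Reactants: 17 caffeic acid
Product: 18 3,4-di-O-acetylcaffeic acid
Conditions: Ac2O (3 equiv), pyridine, rt; aq. HCl work-up
Reagents that add atoms: acetic anhydride, CC(=O)OC(C)=O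
Why: Standard acetylation of both phenols protects the catechol from oxidation and from self-acylation in the next step; any mixed anhydride is hydrolysed on work-up.

Step 11
Reactants: 16 3,4-O-isopropylidene-1,5-quinide; 18 3,4-di-O-acetylcaffeic acid
Product: 20 1-O-(3,4-di-O-acetylcaffeoyl)-3,4-O-isopropylidene-1,5-quinide, via di-O-acetylcaffeoyl chloride 19 (not isolated)
Conditions: 18, (COCl)2 (1.5 equiv), Me2NCHO (cat.), CH2Cl2, rt, evaporate; then 16, pyridine (3 equiv), 4-(dimethylamino)pyridine (0.5 equiv), CH2Cl2, rt
Reagents that add atoms: 3,4-di-O-acetylcaffeic acid (18), CC(=O)Oc1ccc(/C=C/C(=O)O)cc1OC(C)=O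
Why: Acylation of the tertiary alcohol with an acid chloride under nucleophilic catalysis; O1 is the only free hydroxyl and is held equatorial and exposed on the bicyclic lactone, so no regiochemical choice arises.

Step 12
Reactants: 20 1-O-(3,4-di-O-acetylcaffeoyl)-3,4-O-isopropylidene-1,5-quinide
Product: 21 1-O-caffeoylquinic acid
Conditions: 1 M aq. HCl/THF (1:4), rt, several days; lyophilisation, reversed-phase chromatography
Reagents that add atoms: water, O
Why: Acid hydrolysis should remove the acetonide and both aryl acetates and open the strained γ-lactone to the acid, while the hindered tertiary cinnamate, the slowest ester to hydrolyse, survives; no base is used, so acyl migration and catechol oxidation are avoided.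

## Compound list

1 | (S)-malic acid | O[C@@H](CC(=O)O)C(=O)O | starting material
2 | pivalaldehyde (2,2-dimethylpropanal) | CC(C)(C)C=O | starting material
3 | 2-[(2S,4S)-2-tert-butyl-5-oxo-1,3-dioxolan-4-yl]acetic acid (cis) | CC(C)(C)[C@H]1O[C@@H](CC(=O)O)C(=O)O1 | intermediate
4 | allyl bromide | C=CCBr | starting material
5 | dilithium 2-[(2S)-2-tert-butyl-5-oxido-1,3-dioxol-4-yl]acetate (enolate carboxylate of 3) | [Li+].[Li+].CC(C)(C)[C@H]1OC(CC(=O)[O-])=C([O-])O1 | intermediate (not isolated)
6 | 2-[(2S,4S)-2-tert-butyl-5-oxo-4-(prop-2-en-1-yl)-1,3-dioxolan-4-yl]acetic acid (allyl trans to tert-butyl) | C=CC[C@@]1(CC(=O)O)O[C@H](C(C)(C)C)OC1=O | intermediate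
7 | tributyl[(E)-2-phenylethenyl]stannane | CCCC[Sn](CCCC)(CCCC)/C=C/c1ccccc1 | starting material
8 | 2-[(2S,4S)-2-tert-butyl-5-oxo-4-(prop-2-en-1-yl)-1,3-dioxolan-4-yl]acetyl chloride | C=CC[C@@]1(CC(=O)Cl)O[C@H](C(C)(C)C)OC1=O | intermediate (not isolated)
9 | (2S,5S)-2-tert-butyl-5-[(3E)-2-oxo-4-phenylbut-3-en-1-yl]-5-(prop-2-en-1-yl)-1,3-dioxolan-4-one | C=CC[C@@]1(CC(=O)/C=C/c2ccccc2)O[C@H](C(C)(C)C)OC1=O | intermediate
10 | (2S,5S)-2-tert-butyl-5-[(2R,3E)-2-hydroxy-4-phenylbut-3-en-1-yl]-5-(prop-2-en-1-yl)-1,3-dioxolan-4-one | C=CC[C@@]1(C[C@@H](O)/C=C/c2ccccc2)O[C@H](C(C)(C)C)OC1=O | intermediate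
11 | (2S,5S)-2-tert-butyl-5-[(2R,3E)-2-(tert-butyldimethylsilyloxy)-4-phenylbut-3-en-1-yl]-5-(prop-2-en-1-yl)-1,3-dioxolan-4-one | C=CC[C@@]1(C[C@@H](O[Si](C)(C)C(C)(C)C)/C=C/c2ccccc2)O[C@H](C(C)(C)C)OC1=O | intermediate
12 | (2R)-2-(tert-butyldimethylsilyloxy)-3-[(2S,4R)-2-tert-butyl-5-oxo-4-(2-oxoethyl)-1,3-dioxolan-4-yl]propanal | O=CC[C@@]1(C[C@@H](O[Si](C)(C)C(C)(C)C)C=O)O[C@H](C(C)(C)C)OC1=O | intermediate
13 | 5-O-TBS-quinic acid O1,C7-pivalaldehyde dioxolanone (O3-H, O4-H and O1 on one face; O5-TBS and C7 on the other; acetal carbon S) | CC(C)(C)[C@H]1O[C@@]2(C[C@@H](O[Si](C)(C)C(C)(C)C)[C@H](O)[C@H](O)C2)C(=O)O1 | intermediate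
14 | 3,4-O-isopropylidene-5-O-TBS-quinic acid O1,C7-pivalaldehyde dioxolanone | CC(C)(C)[C@H]1O[C@@]2(C[C@@H](O[Si](C)(C)C(C)(C)C)[C@@H]3OC(C)(C)O[C@@H]3C2)C(=O)O1 | intermediate
15 | 3,4-O-isopropylidenequinic acid O1,C7-pivalaldehyde dioxolanone (free O5-H) | CC(C)(C)[C@H]1O[C@@]2(C[C@@H](O)[C@@H]3OC(C)(C)O[C@@H]3C2)C(=O)O1 | intermediate (not isolated)
16 | 3,4-O-isopropylidene-1,5-quinide (quinic acid 1,5-lactone 3,4-acetonide, free O1-H) | O[C@@]12C[C@@H](OC1=O)[C@@H]3OC(C)(C)O[C@@H]3C2 | intermediate
17 | caffeic acid | OC(=O)/C=C/c1ccc(O)c(O)c1 | starting material
18 | 3,4-di-O-acetylcaffeic acid | CC(=O)Oc1ccc(/C=C/C(=O)O)cc1OC(C)=O | intermediate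
19 | 3,4-di-O-acetylcaffeoyl chloride | CC(=O)Oc1ccc(/C=C/C(=O)Cl)cc1OC(C)=O | intermediate (not isolated)
20 | 1-O-(3,4-di-O-acetylcaffeoyl)-3,4-O-isopropylidene-1,5-quinide | CC(=O)Oc1ccc(/C=C/C(=O)O[C@@]23C[C@@H](OC2=O)[C@@H]4OC(C)(C)O[C@@H]4C3)cc1OC(C)=O | intermediate
21 | 1-O-caffeoylquinic acid | O=C(/C=C/c1ccc(O)c(O)c1)O[C@]1(C(=O)O)C[C@@H](O)[C@H](O)[C@H](O)C1 | target

## Step count and risks

Total: 12 steps, with the two acid chloride formations run in one pot with their couplings. Longest linear sequence: 11 steps (steps 1–9, 11 and 12). Step 10 is a one-step side branch.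

**Step 7 (key step).**
- Risk: facial discrimination in the ketyl–aldehyde closure may be incomplete, giving the all-cis 3,4,5 isomer or a trans-diol. Simple reduction of the aldehydes, loss of the C5 silyloxy group after over-reduction, or aldol self-condensation of the dialdehyde may compete.
- Fallback: this sets out from 11 and builds the ring before its oxygens. Ring-closing metathesis with second-generation Grubbs catalyst, RuCl2(=CHPh)(H2IMes)(PCy3), in CH2Cl2 at 40 °C should expel styrene and give the spiro cyclohexene with a C3=C4 double bond F1. Dihydroxylation with catalytic OsO4 and NMO in aqueous acetone should then deliver the cis-diol anti to the allylic silyloxy group. The route is rejoined at 13.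

**Step 4.**
- Risk: facial selectivity of hydride delivery may be poor, because the "small" substituent is a CH2 attached to a quaternary carbon and the remote C1 centre may be mismatched. The free γ-hydroxyl may also translactonise onto the dioxolanone during work-up.
- Fallback: this sets out from 9 and replaces reagent control by separation and recycling. Luche reduction (NaBH4, CeCl3·7H2O, MeOH, −78 °C) should give 10 together with its C5 epimer (2S,5S)-2-tert-butyl-5-[(2S,3E)-2-hydroxy-4-phenylbut-3-en-1-yl]-5-(prop-2-en-1-yl)-1,3-dioxolan-4-one F2. The two are separated by chromatography, and F2 is oxidised back to 9 with Dess–Martin periodinane and resubmitted. The route is rejoined at 10.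

**Step 3.**
- Risk: the acyl–palladium intermediate may decarbonylate before transmetalation, or the β-oxy ketone product may eliminate the acetal oxygen on prolonged heating.
- Fallback: this sets out from 6. The acid is converted with ethanethiol, DCC and catalytic 4-(dimethylamino)pyridine into the S-ethyl thioester of 6 F3. Liebeskind–Srogl coupling with (E)-2-phenylethenylboronic acid then follows, using Pd2(dba)3, tri(2-furyl)phosphine and copper thiophene-2-carboxylate, Cu(O2CC4H3S) (monovalent copper), in THF at 50 °C, base-free. The route is rejoined at 9.

**Step 9.**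
- Risk: desilylation may not be followed by clean acyl transfer. The C5 alcohol may persist, the hemiacetal ester may fail to collapse, or the basic fluoride may cause silyl migration or oligomerisation through the tertiary alkoxide.
- Fallback: this sets out from 13 and bypasses 14. Full hydrolysis with aqueous HCl in THF at 50 °C removes the pivalaldehyde acetal and the silyl ether to give (−)-quinic acid F4. The known one-pot acetonide formation and lactonisation (acetone, 2,2-dimethoxypropane, TsOH·H2O, reflux) then rejoins the route at 16.

**Step 11.**
- Risk: acylation of the tertiary hydroxyl may be sluggish, and the aryl acetates of the acid chloride may transfer acetyl to O1 instead.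
- Fallback: this sets out from 16 and builds the cinnamate on the ring. Esterification with diethylphosphonoacetic acid, DCC and 4-(dimethylamino)pyridine proceeds through a reactive phosphonoketene, which acylates hindered alcohols, and gives 1-O-(diethoxyphosphorylacetyl)-3,4-O-isopropylidene-1,5-quinide F5. Horner–Wadsworth–Emmons olefination with 3,4-diacetoxybenzaldehyde (LiCl, i-Pr2NEt, MeCN, rt) should then form the E-alkene. The route is rejoined at 20.

## Further compounds

F1 | step 7 | spiro cyclohexene: 5-O-TBS-3,4-dideoxy-3,4-didehydroquinic acid O1,C7-pivalaldehyde dioxolanone | CC(C)(C)[C@H]1O[C@@]2(C[C@@H](O[Si](C)(C)C(C)(C)C)C=CC2)C(=O)O1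
F2 | step 4 | (2S,5S)-2-tert-butyl-5-[(2S,3E)-2-hydroxy-4-phenylbut-3-en-1-yl]-5-(prop-2-en-1-yl)-1,3-dioxolan-4-one (C5 epimer of 10) | C=CC[C@@]1(C[C@H](O)/C=C/c2ccccc2)O[C@H](C(C)(C)C)OC1=O
F3 | step 3 | S-ethyl 2-[(2S,4S)-2-tert-butyl-5-oxo-4-(prop-2-en-1-yl)-1,3-dioxolan-4-yl]ethanethioate | C=CC[C@@]1(CC(=O)SCC)O[C@H](C(C)(C)C)OC1=O
F4 | step 9 | (−)-quinic acid | O[C@]1(C(=O)O)C[C@@H](O)[C@H](O)[C@H](O)C1
F5 | step 11 | 1-O-(diethoxyphosphorylacetyl)-3,4-O-isopropylidene-1,5-quinide | CCOP(=O)(OCC)CC(=O)O[C@@]12C[C@@H](OC1=O)[C@@H]3OC(C)(C)O[C@@H]3C2
A1 | alternative 1 | 3-O-TBS-4,5-O-(2,3-dimethoxybutane-2,3-diyl)-3,4,5-trihydroxycyclohexanone | O=C1C[C@H]2O[C@@](OC)(C)[C@](OC)(C)O[C@@H]2[C@H](O[Si](C)(C)C(C)(C)C)C1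
A2 | alternative 1 | 1-(2,2-dimethoxyethyl)-2-isocyanobenzene | [C-]#[N+]c1ccccc1CC(OC)OC
A3 | alternative 1 | 1-O-(di-O-acetylcaffeoyl)-3-O-TBS-4,5-O-butanediacetal quinic acid 2-(2,2-dimethoxyethyl)anilide | CC(=O)Oc1ccc(/C=C/C(=O)O[C@]2(C(=O)Nc3ccccc3CC(OC)OC)C[C@H]3O[C@@](OC)(C)[C@](OC)(C)O[C@@H]3[C@H](O[Si](C)(C)C(C)(C)C)C2)cc1OC(C)=O
A4 | alternative 2 | buta-1,3-diene | C=CC=C
A5 | alternative 2 | 3-oxoprop-1-en-2-yl (E)-3-(3,4-diacetoxyphenyl)acrylate | CC(=O)Oc1ccc(/C=C/C(=O)OC(=C)C=O)cc1OC(C)=O
A6 | alternative 2 | (S)-1-formylcyclohex-3-en-1-yl (E)-3-(3,4-diacetoxyphenyl)acrylate | CC(=O)Oc1ccc(/C=C/C(=O)O[C@]2(C=O)CC=CCC2)cc1OC(C)=O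
A7 | alternative 3 | ethyl 3-[5-(bromoacetyl)-2,2-dimethyl-1,3-dioxolan-4-yl]-2-oxopropanoate (cis-4,5-disubstituted, configuration as in A8) | CCOC(=O)C(=O)C[C@H]1OC(C)(C)O[C@H]1C(=O)CBr
A8 | alternative 3 | ethyl 5-dehydro-3,4-O-isopropylidenequinate | CCOC(=O)[C@@]1(O)CC(=O)[C@@H]2OC(C)(C)O[C@@H]2C1
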